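Remark: heavy atoms are labelled C1–C23 (with O6, Br12, O17) in the order of the target SMILES. Where a catalyst's sense of induction on a new substrate cannot be known beforehand, the enantiomer named is the one the accepted model predicts, and its mirror image would be used otherwise.

## Structural features

The target is a brominated C20 tetracycle in which ring A (C9, C11, C13, C14, C15, C18) and ring B (C7, C8, C9, C18, C19, C20) form a trans-decalin with the angular methyl C10 on C9. Ring B shares only the spiro carbon C20 with ring C (C2, C3, C4, C5, C21, C20), and O6 ties C5 to C7, so rings C and D (C5, O6, C7, C20, C21) form a 6-oxabicyclo[3.2.1]octane whose one-carbon bridge is the gem-dimethyl carbon C21. There are seven stereocentres (5S, 7R, 9S, 11S, 15R, 18S, 20R): C15–C18–C9–C11 run along ring A, C7 and C20 are adjacent and reach C5 across C21, and three carbons are quaternary (C9, C20, C21), the last two directly bonded. The fragile groups are the equatorial secondary bromide at C11 (open to reduction and to 1,3-elimination toward a C14 enolate, closed to clean substitution because C9 is quaternary), the axial tertiary alcohol at C15 (ionises in strong acid) and the C1=C2 methylene (migrates in acid). The real difficulty is the crowded C20/C21 pair inside the bridged ether together with the position of H7, which lies on the exo face of the oxabicycle, under the syn methyl of C21 and 1,3-diaxial to C10 on ring B, where no hydride can be delivered. The C7–O bond must therefore be fixed before the bridge is closed, and for this reason the C5 stereocentre of the photochemical precursor is chosen as the epimer (5R) of the final C5–O bond, so that ring D is closed last with inversion at C5. A second difficulty is C11: displacement there is blocked by the neopentyl environment and would be diverted by participation of an oxygen on C7, so bromine must arrive as an electrophile. The key step uses the 1,5-relationship of C2 and the carbinol carbon C15 through C20–C19–C18, because a 1,5-diketone of this kind is what an enol–alkene photocycloaddition followed by retro-aldol cleavage delivers, with ring A closed in the same operation.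

## Logic of the disconnections

**33 ⇒ 32.** The O6–C5 bond of ring D is cut, leaving a C7 alkoxide and a C5 leaving group on the opposite face of ring C. The cut is made here because a plan that forms C7–H last (reduction of a C7 hemiketal or oxocarbenium ion) would deliver the hydrogen from the open endo face and give the C7 epimer. The gain is that H7 and O6 on C7 are already in place. The forward step demands substitution with inversion at a hindered ring carbon, an oxygen on C5 of 5R configuration, and no carbonyl at C2 that would let the alkoxide undergo retro-aldol cleavage.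

**32 ⇒ 31 ⇒ 30.** C1=C2 is traced back to the C2 ketone and the C15–C16 bond to the C15 ketone. The order is dictated by hindrance: once C20 is quaternary the C2 ketone is far less reactive than C15, so a methyl nucleophile can be sent to C15 alone. The forward steps demand equatorial attack at C15 (axial OH) and a non-basic methylenation that leaves the β-hydroxy ketone intact.

**30 ⇒ 28 (through 29).** The C7–C20 bond of ring B is cut as an aldol between the C2 enol (nucleophilic at C20) and a C7 aldehyde. This removes the spiro quaternary centre, one ring and two stereocentres at once. The forward step demands that the bulky C21 takes the equatorial position on the new ring B chair (which gives 20R) and that the C7 hydroxyl is equatorial (7R); both are the lower-energy arrangements. It also demands that C20 rather than C14 or the aldehyde α-carbon acts as nucleophile.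

**28 ⇒ 27 ⇒ 26.** The mesylate is traced back to the silyl ether. The exchange is placed here because this is the only stage after the organometallic steps where O5 is the sole hydroxyl. The forward steps must leave the C–O bond at C5 untouched.

**26 ⇒ 24 (through 25).** This is the key disconnection. C15–C18 and C19–C20 are cut and C15–C20 is reconnected, which opens ring A and returns the two ketones to one β-diketone carrying a vinyl group on C9. The gain is one ring, two skeletal bonds and the C18 stereocentre. The forward step demands straight regiochemistry and reaction through the enol tautomer.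

**24 ⇒ 23 ⇒ 21 + 15.** C20–C15 is cut as an aldol followed by oxidation. An aldehyde is used rather than an acyl halide because C20 lies next to quaternary C21 and would be O-acylated. The forward step needs the C2 enolate regiospecifically on the C20 side, which only conjugate addition to a C20=C21 enone provides.

**21 ⇒ 20 ⇒ 19 ⇒ 18 ⇒ 17 ⇒ 16.** The second C21 methyl is removed (conjugate addition, no new stereocentre), then the silyl group. The C5 oxygen is traced through a β,γ-epoxy ketal to a deconjugated ketal of a commercial enone. The forward demand is a single enantioselective epoxidation.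

**15 ⇒ 12 + 13.** C13–C14 is cut as alkylation of an acetaldehyde azaenolate by a primary triflate. This brings in C14 and C15 without ever placing a double bond next to the bromide. The forward step demands attack at the primary carbon without elimination.

**12 ⇒ 11 ⇒ 9 (through 10).** The C11–Br bond is cut as electrophilic α-bromination of an aldehyde. The reason is that no displacement at C11 is needed. The forward step demands catalyst-controlled facial selectivity next to a quaternary carbon.

**9 ⇒ 8 ⇒ 7 ⇒ 5 + 6.** C9–C11 is cut as a branched-selective allylic alkylation with a malonate. This sets the C9 quaternary centre and creates the vinyl group (C18=C19) in one step. The forward step demands attack at the more substituted allyl terminus and a pure E alkene.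

**5 ⇒ 4 ⇒ 3 ⇒ 1 + 2.** C9=C18 is cut by Horner–Wadsworth–Emmons olefination. The forward step demands separation of the E isomer.

## Other disconnections considered

Alternative 1: The cut is C7–C20, made across a nine-membered ring. In the forward step BF3·OEt2 would ionise the α-acetoxy ether A1 to the C7 oxocarbenium ion, and C20 of the allylsilane would attack it, closing rings B and D, expelling silicon and leaving the C1=C2 methylene in A2 (the C15 triethylsilyl ether of 33).
- In its favour: the bond to C7 is made by carbon and not by hydride, so H7 can lie on the hindered face. This is the same stereochemical logic as the chosen plan, and on this point the two are equal.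
- Better than the chosen plan: the exocyclic methylene appears without olefinating a hindered ketone, and two rings form in one step.
- Against it: A1 needs a nine-membered ring in which O6 joins two hindered secondary carbons, and a tetrasubstituted allylsilane in the correct position. The tertiary silyl ether at C15 must survive BF3. Protodesilylation competes. The face of the medium-ring oxocarbenium ion that is attacked is not biased by a chair as it is in step 20.
- Comparison: the end game would be shorter, but the medium ring and the allylsilane would probably cost more steps than they save, and ring A with its bromide would still need a separate solution.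

Alternative 2: The cuts are C20–C21 and C2–C3. In the forward step Me2AlCl would promote a Diels–Alder reaction of the allenyl ketone A3 with 4-methylpenta-1,3-diene A4 to give the spiro ketone A5.
- In its favour: ring C and both adjacent quaternary carbons form at once from an achiral, commercial diene, and the ortho rule points to the required regiochemistry.
- Better than the chosen plan: no chiral ring C building block is needed and the methylene is present from the start.
- Against it: A4 carries a Z methyl on the reacting terminus, so its s-cis form is strained and the diene is sluggish, and the new C20–C21 bond joins two fully substituted carbons in the transition state. Facial selectivity at C20 is not secured by any obvious feature. A5 then still lacks the C5 oxygen and ring D, which would have to come from the unactivated C4=C5 alkene in the presence of the more reactive methylene, and C7 would need reduction to the equatorial alcohol.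
- Comparison: the mechanism is thermal and convergent where the chosen plan is photochemical and linear in its late part. If the bromodecalin A3 were short to make, the overall count could be lower, but the late oxygenation would take back much of the gain.

Alternative 3: The cut is O6–C5 with C5 as a methylene group. In the forward step the C7 alcohol A6, with PhI(OAc)2, I2 and visible light, would give a hypoiodite and then an alkoxy radical that abstracts the axial C5 hydrogen; oxidation and ring closure would give A7.
- In its favour: the C7–O bond is set beforehand by the same aldol logic as in the chosen plan (equal), and the configuration at C5 is dictated by the bridge.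
- Better than the chosen plan: no oxygen has to be carried at C5, so ring C would come directly from 16, and steps 10–13, 18 and 19 would disappear.
- Against it: the alkoxy radical at C7 is attached to quaternary C20 next to the C2 ketone, so β-scission of C7–C20 to a tertiary α-keto radical, which also relieves the C20/C21 strain, is a serious competitor. Several other hydrogens are in 1,5-relationship (the C21 methyls, C18–H, C11–H, C10), so site selectivity is uncertain. The C15 alcohol must be protected because its own alkoxy radical would fragment.
- Comparison: it is shorter in steps and equal in stereochemical logic, but it rests on a radical step with two plausible diversions, where the chosen plan uses a polar displacement.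

Key step: step 17

## Route

Step 1
Reactants: 1 4,4-dimethoxybutan-2-one; 2 triethyl phosphonoacetate
Product: 3 ethyl (2E)-5,5-dimethoxy-3-methylpent-2-enoate
Conditions: NaH, THF, 0 °C → reflux; chromatographic removal of the Z isomer
Reagents that add atoms: none
Why: Horner–Wadsworth–Emmons olefination of a methyl ketone; the ester is expected trans to the larger CH2CH(OMe)2 group, and the pure E alkene is needed because it fixes the configuration of C9 in step 4.

Step 2
Reactants: 3 ethyl (2E)-5,5-dimethoxy-3-methylpent-2-enoate
Product: 4 (2E)-5,5-dimethoxy-3-methylpent-2-en-1-ol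
Conditions: i-Bu2AlH, CH2Cl2, −78 → 0 °C
Reagents that add atoms: none
Why: 1,2-reduction of an enoate with i-Bu2AlH; the acetal and the alkene geometry are not affected.

Step 3
Reactants: 4 (2E)-5,5-dimethoxy-3-methylpent-2-en-1-ol
Product: 5 (2E)-5,5-dimethoxy-3-methylpent-2-en-1-yl methyl carbonate
Conditions: ClCO2Me, pyridine, CH2Cl2, 0 °C
Reagents that add atoms: methyl chloroformate, COC(=O)Cl
Why: acylation of a primary allylic alcohol; the carbonate is the leaving group for step 4 and supplies its own base (methoxide) on ionisation.

Step 4
Reactants: 5 (2E)-5,5-dimethoxy-3-methylpent-2-en-1-yl methyl carbonate; 6 dimethyl propanedioate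
Product: 7 dimethyl 2-[(3S)-5,5-dimethoxy-3-methylpent-1-en-3-yl]propanedioate
Conditions: [Ir(cod)Cl]2 (2 mol %), O,O′-(1,1′-binaphthalene-2,2′-diyl) N,N-bis(1-phenylethyl)phosphoramidite (4 mol %, enantiomer giving 3S), TBD (10 mol %), THF, rt
Reagents that add atoms: none
Why: iridium-catalysed branched-selective asymmetric allylic alkylation (Tsuji–Trost type); the malonate carbon (C11) bonds to the more substituted allyl terminus (C9) and the allyl backbone becomes the C18=C19 vinyl group; the E geometry from step 1 and the ligand together fix the face of attack, giving the 3S quaternary centre.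

Step 5
Reactants: 7 dimethyl 2-[(3S)-5,5-dimethoxy-3-methylpent-1-en-3-yl]propanedioate
Product: 8 methyl (3R)-3-ethenyl-5,5-dimethoxy-3-methylpentanoate
Conditions: LiCl, H2O, DMSO, 150 °C
Reagents that add atoms: none
Why: Krapcho dealkoxycarbonylation of a malonate; the quaternary centre is untouched (the descriptor changes only through the priority rules).

Step 6
Reactants: 8 methyl (3R)-3-ethenyl-5,5-dimethoxy-3-methylpentanoate
Product: 9 (3S)-3-ethenyl-5,5-dimethoxy-3-methylpentanal
Conditions: i-Bu2AlH, toluene, −78 °C
Reagents that add atoms: none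
Why: partial reduction of an ester through the tetrahedral aluminate that is stable at −78 °C; gives the aldehyde whose α-carbon is C11.

Step 7
Reactants: 9 (3S)-3-ethenyl-5,5-dimethoxy-3-methylpentanal
Product: 11 (2R,3S)-2-bromo-3-ethenyl-5,5-dimethoxy-3-methylpentan-1-ol, via α-bromo aldehyde 10 (not isolated)
Conditions: (2S,5S)-2,5-diphenylpyrrolidine (20 mol %), 4,4-dibromo-2,6-di-tert-butylcyclohexa-2,5-dien-1-one, PhCO2H, CH2Cl2/pentane, −40 °C; then NaBH4, MeOH, −40 → 0 °C
Reagents that add atoms: 4,4-dibromo-2,6-di-tert-butylcyclohexa-2,5-dien-1-one, O=C1C(C(C)(C)C)=CC(Br)(Br)C=C1C(C)(C)C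
Why: enamine-catalysed asymmetric α-bromination of an aldehyde; bromine arrives as an electrophile on the enamine face left open by the C2-symmetric catalyst, so C11 is set under catalyst control without any displacement at the neopentyl carbon, and reduction in the same flask gives a configurationally stable bromohydrin.

Step 8
Reactants: 11 (2R,3S)-2-bromo-3-ethenyl-5,5-dimethoxy-3-methylpentan-1-ol
Product: 12 (2R,3S)-2-bromo-3-ethenyl-5,5-dimethoxy-3-methylpentyl trifluoromethanesulfonate
Conditions: Tf2O, 2,6-lutidine, CH2Cl2, −78 °C; cold work-up, used at once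
Reagents that add atoms: trifluoromethanesulfonic anhydride, O=S(=O)(OS(=O)(=O)C(F)(F)F)C(F)(F)F
Why: sulfonylation of a primary alcohol; 2-bromoalkyl triflates are usable alkylating agents, and the C11–Br bond is not involved.

Step 9
Reactants: 12 (2R,3S)-2-bromo-3-ethenyl-5,5-dimethoxy-3-methylpentyl trifluoromethanesulfonate; 13 acetaldehyde N,N-dimethylhydrazone
Product: 15 (4S,5S)-4-bromo-5-ethenyl-7,7-dimethoxy-5-methylheptanal, via dimethylhydrazone 14 (not isolated)
Conditions: 13, LiN(i-Pr)2, THF, 0 °C; then 12, −78 → −40 °C; then aq. CuCl2, pH 7 buffer, THF, rt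
Reagents that add atoms: water, O
Why: alkylation of a lithiated hydrazone (azaenolate alkylation of the Corey–Enders type) at the primary triflate forms C13–C14 and brings in C14 and C15; no alkene is ever placed next to the bromide, and the hydrazone is hydrolysed at neutral pH so the acetal survives.

Step 10
Reactants: 16 3-methylcyclohex-2-en-1-one
Product: 17 7-methyl-1,4-dioxaspiro[4.5]dec-7-ene
Conditions: HOCH2CH2OH, p-TsOH (cat.), benzene, reflux, Dean–Stark
Reagents that add atoms: ethane-1,2-diol, OCCO
Why: ketalisation of a β-substituted enone with migration of the double bond to the β,γ position, which exposes C4/C5 (target labels C21/C5) as an isolated trisubstituted alkene.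

Step 11
Reactants: 17 7-methyl-1,4-dioxaspiro[4.5]dec-7-ene
Product: 18 (7S,8R)-7,8-epoxy-7-methyl-1,4-dioxaspiro[4.5]decane
Conditions: D-fructose-derived Shi ketone (1,2:4,5-di-O-isopropylidene-β-D-erythro-hexo-2,3-diulo-2,6-pyranose, 30 mol %), KHSO5 (Oxone), K2CO3, MeCN/dimethoxymethane/aq. buffer pH 10.5, 0 °C
Reagents that add atoms: potassium peroxymonosulfate, OOS(=O)(=O)[O-].[K+]
Why: Shi asymmetric epoxidation of a trisubstituted alkene through the chiral dioxirane; the spiro transition state places the oxygen on the face that 1-substituted cyclohexenes show with this ketone, which sets the future C5 stereocentre.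

Step 12
Reactants: 18 (7S,8R)-7,8-epoxy-7-methyl-1,4-dioxaspiro[4.5]decane
Product: 19 (4R)-4-hydroxy-3-methylcyclohex-2-en-1-one
Conditions: pyridinium p-toluenesulfonate, acetone/H2O, 40 °C; then Et3N, rt
Reagents that add atoms: water, O
Why: ketal hydrolysis followed by β-elimination of the β,γ-epoxy ketone (E1cB opening at the tertiary C–O bond) gives the γ-hydroxy enone; the C–O bond at the carbinol carbon is not broken, so its configuration is kept.

Step 13
Reactants: 19 (4R)-4-hydroxy-3-methylcyclohex-2-en-1-one
Product: 20 (4R)-4-[(tert-butyldimethylsilyl)oxy]-3-methylcyclohex-2-en-1-one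
Conditions: t-BuMe2SiCl, imidazole, DMF, rt
Reagents that add atoms: tert-butylchlorodimethylsilane, CC(C)(C)[Si](C)(C)Cl
Why: silylation of a secondary alcohol; the silyl ether, unlike an ester or sulfonate, survives the cuprate in step 14.

Step 14
Reactants: 20 (4R)-4-[(tert-butyldimethylsilyl)oxy]-3-methylcyclohex-2-en-1-one
Product: 21 tert-butyl{[(1R)-2,2-dimethyl-4-(trimethylsilyloxy)cyclohex-3-en-1-yl]oxy}dimethylsilane
Conditions: Me2CuLi, Me3SiCl, THF/Et2O, −78 → −30 °C; Et3N, cold NaHCO3 work-up
Reagents that add atoms: lithium dimethylcuprate, [Li+].C[Cu-]C; chlorotrimethylsilane, C[Si](C)(C)Cl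
Why: Me3SiCl-accelerated conjugate addition of a Gilman cuprate to a β,β-disubstituted enone; both substituents on C21 are then methyl, so no stereocentre arises, and the enolate is trapped regiospecifically on the C20 side, which deprotonation of the ketone could not give.

Step 15
Reactants: 21 tert-butyl{[(1R)-2,2-dimethyl-4-(trimethylsilyloxy)cyclohex-3-en-1-yl]oxy}dimethylsilane; 15 (4S,5S)-4-bromo-5-ethenyl-7,7-dimethoxy-5-methylheptanal
Product: 23 (4R)-2-[(4S,5S)-4-bromo-5-ethenyl-1-hydroxy-7,7-dimethoxy-5-methylheptyl]-4-[(tert-butyldimethylsilyl)oxy]-3,3-dimethylcyclohexan-1-one (diastereomers at C15 and C20), via lithium enolate 22 (not isolated)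
Conditions: MeLi, THF, 0 °C; then 15, −78 °C, 15 min; AcOH quench at −78 °C
Reagents that add atoms: none
Why: MeLi cleaves the O–Si bond to the regiodefined lithium enolate, which undergoes aldol addition to the unhindered aldehyde (C20–C15 bond); the two new stereocentres are removed in step 16, and the cold quench keeps the alkoxide from displacing the neopentyl bromide.

Step 16
Reactants: 23 (4R)-2-[(4S,5S)-4-bromo-5-ethenyl-1-hydroxy-7,7-dimethoxy-5-methylheptyl]-4-[(tert-butyldimethylsilyl)oxy]-3,3-dimethylcyclohexan-1-one
Product: 24 (4R)-2-[(4S,5S)-4-bromo-5-ethenyl-7,7-dimethoxy-5-methylheptanoyl]-4-[(tert-butyldimethylsilyl)oxy]-3,3-dimethylcyclohexan-1-one, drawn as its chelated (Z)-enol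
Conditions: Dess–Martin periodinane, NaHCO3, CH2Cl2, 0 °C → rt
Reagents that add atoms: none
Why: Dess–Martin oxidation of a β-hydroxy ketone to the β-diketone under buffered, non-basic conditions that leave bromide, acetal and silyl ether alone.

Step 17
Reactants: 24 (4R)-2-[(4S,5S)-4-bromo-5-ethenyl-7,7-dimethoxy-5-methylheptanoyl]-4-[(tert-butyldimethylsilyl)oxy]-3,3-dimethylcyclohexan-1-one (enol form)
Product: 26 (4R)-2-{[(1S,2S,3S)-3-bromo-2-(2,2-dimethoxyethyl)-2-methyl-6-oxocyclohexyl]methyl}-4-[(tert-butyldimethylsilyl)oxy]-3,3-dimethylcyclohexan-1-one (C20 epimers), via cyclobutanol photoadduct 25 (not isolated)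
Conditions: hν (350 nm, Pyrex), degassed cyclohexane (5 mM), rt; then Et3N (cat.), CH2Cl2, rt
Reagents that add atoms: none
Why: The hydrogen-bonded enol of 24 (chromophore C2(=O)–C20=C15–OH) absorbs at 350 nm and, from its triplet, C15 bonds to the internal vinyl carbon C18; the 1,4-diradical (C19/C20) closes to cyclobutanol 25, a β-hydroxy ketone that cleaves C20–C15 at once by retro-aldol, driven by loss of the four-membered ring and of the crowding at C20. The closest known reaction type is the intramolecular De Mayo reaction (enol–alkene [2+2] photocycloaddition followed by retro-aldol opening). Ring A closes by 6-exo-trig attack of C15 on C18 through the four-atom tether C14–C13–C11–C9; the transient cyclobutane closes by diradical recombination (C20–C19) and is opened again, so the net result is one ring and two skeletal bonds. The one lasting new stereocentre, C18, is α to the C15 ketone and equilibrates (Et3N) so that C19 is equatorial on the ring A chair defined by quaternary C9 and the equatorial C11 bromide (18S); C20 is formed as a mixture and becomes quaternary only in step 20. The step needs straight rather than crossed regiochemistry, which the tether secures (six-membered rather than seven-membered first ring). It needs reaction through the enol and not the diketo form, which irradiation at a wavelength only the enol absorbs and a non-polar solvent secure. It needs the C–Br bond to survive, which it should, being transparent at 350 nm and too far from either radical centre for β-scission.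

Step 18
Reactants: 26 (4R)-2-{[(1S,2S,3S)-3-bromo-2-(2,2-dimethoxyethyl)-2-methyl-6-oxocyclohexyl]methyl}-4-[(tert-butyldimethylsilyl)oxy]-3,3-dimethylcyclohexan-1-one
Product: 27 (4R)-2-{[(1S,2S,3S)-3-bromo-2-(2,2-dimethoxyethyl)-2-methyl-6-oxocyclohexyl]methyl}-4-hydroxy-3,3-dimethylcyclohexan-1-one (C20 epimers)
Conditions: HF·pyridine, pyridine, THF, 0 °C → rt
Reagents that add atoms: none
Why: fluoride-mediated desilylation buffered with pyridine, so the dimethyl acetal is kept and no base is present that could enolise the γ-bromo ketone.

Step 19
Reactants: 27 (4R)-2-{[(1S,2S,3S)-3-bromo-2-(2,2-dimethoxyethyl)-2-methyl-6-oxocyclohexyl]methyl}-4-hydroxy-3,3-dimethylcyclohexan-1-one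
Product: 28 (1R)-3-{[(1S,2S,3S)-3-bromo-2-(2,2-dimethoxyethyl)-2-methyl-6-oxocyclohexyl]methyl}-2,2-dimethyl-4-oxocyclohexyl methanesulfonate (C20 epimers)
Conditions: MeSO2Cl, Et3N, CH2Cl2, −20 → 0 °C
Reagents that add atoms: methanesulfonyl chloride, CS(=O)(=O)Cl
Why: mesylation of the only hydroxyl in the molecule; the C5–O bond is not broken, so the 5R configuration is kept, and the neopentyl mesylate is inert to the acid and organometallic steps that follow.

Step 20
Reactants: 28 (1R)-3-{[(1S,2S,3S)-3-bromo-2-(2,2-dimethoxyethyl)-2-methyl-6-oxocyclohexyl]methyl}-2,2-dimethyl-4-oxocyclohexyl methanesulfonate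
Product: 30 spiro ketol mesylate (target labels 5R,7R,9S,11S,18S,20R: rings A/B/C with C2 and C15 ketones, equatorial C7–OH and C5–OMs), via keto aldehyde 29 (not isolated)
Conditions: 2 M aq. HCl/THF (1:4), rt → 40 °C
Reagents that add atoms: water, O
Why: acetal hydrolysis, then acid-catalysed intramolecular aldol addition of the more substituted enol of the C2 ketone (C20) to the aldehyde, a 6-(enolexo)-exo-trig closure of ring B; in the chair the bulky C21 takes the equatorial and C2 the axial position at C20 (20R), and the C7 hydroxyl is equatorial to avoid the axial C10 methyl (7R). C18 equilibrates to the trans ring fusion, and the ketol cannot dehydrate because C20 is quaternary.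

Step 21
Reactants: 30 spiro ketol mesylate
Product: 31 diol mesylate (target labels 5R,7R,9S,11S,15R,18S,20R: as 30 with C15 bearing CH3 and axial OH)
Conditions: MeMgBr, CeCl3, THF, −78 °C
Reagents that add atoms: methylmagnesium bromide, C[Mg]Br
Why: organocerium 1,2-addition, weakly basic so neither enolisation toward the γ-bromide nor retro-aldol of the cerium alkoxide should intervene; the C2 ketone, flanked by spiro C20, is far more hindered than C15, and the methyl enters equatorially, away from the axial C10 methyl, giving the axial alcohol (15R).

Step 22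
Reactants: 31 diol mesylate
Product: 32 methylene diol mesylate (target labels 5R,7R,9S,11S,15R,18S,20R: as 31 with C2=C1H2)
Conditions: Cp2Ti(μ-Cl)(μ-CH2)AlMe2 (Tebbe reagent, excess), pyridine, THF/toluene, −40 °C → rt
Reagents that add atoms: Tebbe reagent Cp2Ti(μ-Cl)(μ-CH2)AlMe2, C[Al-]1(C)C[Ti]([Cl+]1)(C2C=CC=C2)C3C=CC=C3
Why: Tebbe methylenation through the titanium methylidene ([2+2] and retro-[2+2] with the carbonyl) works on hindered, enolisable ketones and is not basic, so the β-hydroxy ketone is not opened by retro-aldol; the hydroxyls only consume reagent.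

Step 23
Reactants: 32 methylene diol mesylate
Product: 33 CNP0412361.2 (5S,7R,9S,11S,15R,18S,20R)
Conditions: KOt-Bu, THF, 0 °C → rt
Reagents that add atoms: none
Why: intramolecular Williamson etherification, 5-exo-tet: the C7 alkoxide displaces the C5 mesylate with inversion (5R → 5S), forming O6–C5 and ring D; H7 and the C7–O bond were fixed in step 20, so no reagent has to approach the hindered face of C7, and with C2 now a methylene the alkoxide has no retro-aldol path.

## Compound list

1 | 4,4-dimethoxybutan-2-one | CC(=O)CC(OC)OC | starting material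
2 | triethyl phosphonoacetate | CCOC(=O)CP(=O)(OCC)OCC | starting material
3 | ethyl (2E)-5,5-dimethoxy-3-methylpent-2-enoate | CCOC(=O)/C=C(\C)CC(OC)OC | intermediate
4 | (2E)-5,5-dimethoxy-3-methylpent-2-en-1-ol | OC/C=C(\C)CC(OC)OC | intermediate
5 | (2E)-5,5-dimethoxy-3-methylpent-2-en-1-yl methyl carbonate | COC(=O)OC/C=C(\C)CC(OC)OC | intermediate
6 | dimethyl propanedioate (dimethyl malonate) | COC(=O)CC(=O)OC | starting material
7 | dimethyl 2-[(3S)-5,5-dimethoxy-3-methylpent-1-en-3-yl]propanedioate | COC(=O)C(C(=O)OC)[C@](C)(C=C)CC(OC)OC | intermediate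
8 | methyl (3R)-3-ethenyl-5,5-dimethoxy-3-methylpentanoate | COC(=O)C[C@](C)(C=C)CC(OC)OC | intermediate
9 | (3S)-3-ethenyl-5,5-dimethoxy-3-methylpentanal | O=CC[C@](C)(C=C)CC(OC)OC | intermediate
10 | (2R,3S)-2-bromo-3-ethenyl-5,5-dimethoxy-3-methylpentanal | O=C[C@H](Br)[C@](C)(C=C)CC(OC)OC | intermediate (not isolated)
11 | (2R,3S)-2-bromo-3-ethenyl-5,5-dimethoxy-3-methylpentan-1-ol | OC[C@H](Br)[C@](C)(C=C)CC(OC)OC | intermediate
12 | (2R,3S)-2-bromo-3-ethenyl-5,5-dimethoxy-3-methylpentyl trifluoromethanesulfonate | O=S(=O)(OC[C@H](Br)[C@](C)(C=C)CC(OC)OC)C(F)(F)F | intermediate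
13 | acetaldehyde N,N-dimethylhydrazone | CC=NN(C)C | starting material
14 | (4S,5S)-4-bromo-5-ethenyl-7,7-dimethoxy-5-methylheptanal N,N-dimethylhydrazone | CN(C)N=CCC[C@H](Br)[C@](C)(C=C)CC(OC)OC | intermediate (not isolated)
15 | (4S,5S)-4-bromo-5-ethenyl-7,7-dimethoxy-5-methylheptanal | O=CCC[C@H](Br)[C@](C)(C=C)CC(OC)OC | intermediate
16 | 3-methylcyclohex-2-en-1-one | CC1=CC(=O)CCC1 | starting material
17 | 7-methyl-1,4-dioxaspiro[4.5]dec-7-ene | CC1=CCCC2(C1)OCCO2 | intermediate
18 | (7S,8R)-7,8-epoxy-7-methyl-1,4-dioxaspiro[4.5]decane | O1CCOC12CC[C@H]3O[C@@]3(C)C2 | intermediate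
19 | (4R)-4-hydroxy-3-methylcyclohex-2-en-1-one | O=C1C=C(C)[C@H](O)CC1 | intermediate
20 | (4R)-4-[(tert-butyldimethylsilyl)oxy]-3-methylcyclohex-2-en-1-one | O=C1C=C(C)[C@H](O[Si](C)(C)C(C)(C)C)CC1 | intermediate
21 | tert-butyl{[(1R)-2,2-dimethyl-4-(trimethylsilyloxy)cyclohex-3-en-1-yl]oxy}dimethylsilane | C[Si](C)(C)OC1=CC(C)(C)[C@H](O[Si](C)(C)C(C)(C)C)CC1 | intermediate
22 | lithium (4R)-4-[(tert-butyldimethylsilyl)oxy]-3,3-dimethylcyclohex-1-en-1-olate | [Li+].[O-]C1=CC(C)(C)[C@H](O[Si](C)(C)C(C)(C)C)CC1 | intermediate (not isolated)
23 | (4R)-2-[(4S,5S)-4-bromo-5-ethenyl-1-hydroxy-7,7-dimethoxy-5-methylheptyl]-4-[(tert-butyldimethylsilyl)oxy]-3,3-dimethylcyclohexan-1-one (diastereomers at C15 and C20) | O=C1CC[C@@H](O[Si](C)(C)C(C)(C)C)C(C)(C)C1C(O)CC[C@H](Br)[C@](C)(C=C)CC(OC)OC | intermediate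
24 | (4R)-2-[(4S,5S)-4-bromo-5-ethenyl-7,7-dimethoxy-5-methylheptanoyl]-4-[(tert-butyldimethylsilyl)oxy]-3,3-dimethylcyclohexan-1-one, chelated (Z)-enol (photochemical precursor) | O=C1CC[C@@H](O[Si](C)(C)C(C)(C)C)C(C)(C)/C1=C(/O)CC[C@H](Br)[C@](C)(C=C)CC(OC)OC | intermediate
25 | cyclobutanol photoadduct (C15–C18 and C20–C19 formed; ring-fusion centres unassigned) | O=C1CC[C@@H](O[Si](C)(C)C(C)(C)C)C(C)(C)C12CC3C2(O)CC[C@H](Br)[C@@]3(C)CC(OC)OC | intermediate (not isolated)
26 | (4R)-2-{[(1S,2S,3S)-3-bromo-2-(2,2-dimethoxyethyl)-2-methyl-6-oxocyclohexyl]methyl}-4-[(tert-butyldimethylsilyl)oxy]-3,3-dimethylcyclohexan-1-one (C20 epimers; product of the key step) | O=C1CC[C@@H](O[Si](C)(C)C(C)(C)C)C(C)(C)C1C[C@@H]1C(=O)CC[C@H](Br)[C@@]1(C)CC(OC)OC | intermediate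
27 | (4R)-2-{[(1S,2S,3S)-3-bromo-2-(2,2-dimethoxyethyl)-2-methyl-6-oxocyclohexyl]methyl}-4-hydroxy-3,3-dimethylcyclohexan-1-one (C20 epimers) | O=C1CC[C@@H](O)C(C)(C)C1C[C@@H]1C(=O)CC[C@H](Br)[C@@]1(C)CC(OC)OC | intermediate
28 | (1R)-3-{[(1S,2S,3S)-3-bromo-2-(2,2-dimethoxyethyl)-2-methyl-6-oxocyclohexyl]methyl}-2,2-dimethyl-4-oxocyclohexyl methanesulfonate (C20 epimers) | O=C1CC[C@@H](OS(C)(=O)=O)C(C)(C)C1C[C@@H]1C(=O)CC[C@H](Br)[C@@]1(C)CC(OC)OC | intermediate
29 | (1R)-3-{[(1S,2S,3S)-3-bromo-2-methyl-6-oxo-2-(2-oxoethyl)cyclohexyl]methyl}-2,2-dimethyl-4-oxocyclohexyl methanesulfonate | O=C1CC[C@@H](OS(C)(=O)=O)C(C)(C)C1C[C@@H]1C(=O)CC[C@H](Br)[C@@]1(C)CC=O | intermediate (not isolated)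
30 | spiro ketol mesylate (5R,7R,9S,11S,18S,20R; C2 and C15 ketones, equatorial C7–OH, C5–OMs) | O=C1CC[C@@H](OS(C)(=O)=O)C(C)(C)[C@@]12C[C@@H]3C(=O)CC[C@H](Br)[C@@]3(C)C[C@H]2O | intermediate
31 | diol mesylate (5R,7R,9S,11S,15R,18S,20R; C15 methyl carbinol) | O=C1CC[C@@H](OS(C)(=O)=O)C(C)(C)[C@@]12C[C@@H]3[C@](C)(O)CC[C@H](Br)[C@@]3(C)C[C@H]2O | intermediate
32 | methylene diol mesylate (5R,7R,9S,11S,15R,18S,20R) | C=C1CC[C@@H](OS(C)(=O)=O)C(C)(C)[C@@]12C[C@@H]3[C@](C)(O)CC[C@H](Br)[C@@]3(C)C[C@H]2O | intermediate
33 | CNP0412361.2 (5S,7R,9S,11S,15R,18S,20R) | C=C1CC[C@@H]2O[C@@H]3C[C@]4(C)[C@@H](Br)CC[C@@](C)(O)[C@H]4C[C@]13C2(C)C | target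

## Step count and least certain steps

Total step count: 23. Longest linear sequence: 18 steps (steps 1–9, then 15–23); the ring C branch (steps 10–14) joins at step 15.

**Step 17 (key step).** The most likely failure is too low a population of the planar chelated enol, because the chain on C15 is pressed against the C21 methyl groups (allylic 1,3-strain). The diketo tautomer barely absorbs at 350 nm, and where it does it would undergo Norrish-type α-cleavage at crowded C20 rather than cycloaddition, so conversion stalls or fragments accumulate.
Fallback, from 24 back to 26: fix the enol before irradiation. Me3SiCl/Et3N should convert 24 into its trimethylsilyl enol ether F9 (the silyl group moves between the two oxygens, so the isomer with the C20=C15 bond is available). Irradiation of this β-silyloxy enone should give the silylated cyclobutanol photoadduct F10. K2CO3 in MeOH removes the trimethylsilyl group and triggers the retro-aldol opening to 26.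

**Step 4.** The risk is poor branched-to-linear selectivity and modest enantioselection, because the two substituents on the reacting allyl terminus (methyl and CH2CH(OMe)2) are both alkyl and of similar size.
Fallback, from 3 back to 9, auxiliary-controlled conjugate addition: LiOH gives the acid F1. Pivaloyl chloride/Et3N and lithiated (4S)-4-phenyl-1,3-oxazolidin-2-one give the enoyl imide F2. CH2=CHMgBr with CuBr·SMe2 adds the vinyl group to the β-carbon from the face away from the phenyl group of the chelated s-cis imide, giving the imide F3. LiBH4 gives the alcohol F4, and Dess–Martin oxidation returns 9.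

**Step 7.** The risk is slow enamine formation from the β-quaternary aldehyde, which leaves room for unselective bromination, and epimerisation of the α-bromo aldehyde before it is reduced; either erodes the configuration at C11.
Fallback, from 8 back to 11, enolate bromination under auxiliary control: LiOH gives the acid F5. Pivaloyl chloride/Et3N and lithiated (4R)-4-benzyl-1,3-oxazolidin-2-one give the imide F6. Bu2BOTf/i-Pr2NEt followed by N-bromosuccinimide brominates the Z boron enolate from the face away from the benzyl group, giving the bromo imide F7. LiBH4 releases 11.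

**Step 9.** The risk is loss of HOTf or HBr from the β-bromo triflate to the strongly basic azaenolate, or bromine-assisted ionisation of the triflate with capture by the acetal oxygen, instead of substitution at C13.
Fallback, from 9 back to 15, with no sulfonate at all: brominate 9 as in step 7 to 10, but intercept 10 with (triphenylphosphoranylidene)acetaldehyde instead of NaBH4 to give the enal F8. Reduce the conjugated double bond alone by iminium-catalysed transfer hydrogenation (Hantzsch ester, dibenzylammonium trifluoroacetate), which touches neither the vinyl group nor the bromide, to reach 15.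

**Step 23.** The risk is base-induced elimination of the mesylate toward C4 in place of substitution, because the substitution requires ring C to leave its chair so that O6 can reach the back of the C5–O bond.
Fallback, from 28 to 33, closing ring D without an alkoxide:
- Me3SiCl/Et3N in DMF at 80 °C converts 28 into the bis(silyl enol ether) F11.
- Catalytic Me3SiOTf at −78 °C ionises the dimethyl acetal, and the C2 enol ether attacks through C20 (Mukaiyama reaction with an acetal), giving the C7 methyl ether F12 after work-up.
- Heating F12 in toluene with 2,6-di-tert-butylpyridine lets the ether oxygen displace the mesylate and lose its methyl group as methyl methanesulfonate, giving the tetracyclic diketone F13.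
- MeMgBr/CeCl3 gives the hydroxy ketone F14, and methylenation with Cp2Ti(μ-Cl)(μ-CH2)AlMe2 gives 33.

## Further compounds

F1 | step 4 | (2E)-5,5-dimethoxy-3-methylpent-2-enoic acid | OC(=O)/C=C(\C)CC(OC)OC
F2 | step 4 | (4S)-3-[(2E)-5,5-dimethoxy-3-methylpent-2-enoyl]-4-phenyl-1,3-oxazolidin-2-one | O=C1OC[C@H](c2ccccc2)N1C(=O)/C=C(\C)CC(OC)OC
F3 | step 4 | (4S)-3-[(3R)-3-ethenyl-5,5-dimethoxy-3-methylpentanoyl]-4-phenyl-1,3-oxazolidin-2-one | O=C1OC[C@H](c2ccccc2)N1C(=O)C[C@](C)(C=C)CC(OC)OC
F4 | step 4 | (3S)-3-ethenyl-5,5-dimethoxy-3-methylpentan-1-ol | OCC[C@](C)(C=C)CC(OC)OC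
F5 | step 7 | (3R)-3-ethenyl-5,5-dimethoxy-3-methylpentanoic acid | OC(=O)C[C@](C)(C=C)CC(OC)OC
F6 | step 7 | (4R)-4-benzyl-3-[(3R)-3-ethenyl-5,5-dimethoxy-3-methylpentanoyl]-1,3-oxazolidin-2-one | O=C1OC[C@@H](Cc2ccccc2)N1C(=O)C[C@](C)(C=C)CC(OC)OC
F7 | step 7 | (4R)-4-benzyl-3-[(2R,3S)-2-bromo-3-ethenyl-5,5-dimethoxy-3-methylpentanoyl]-1,3-oxazolidin-2-one | O=C1OC[C@@H](Cc2ccccc2)N1C(=O)[C@H](Br)[C@](C)(C=C)CC(OC)OC
F8 | step 9 | (2E,4S,5S)-4-bromo-5-ethenyl-7,7-dimethoxy-5-methylhept-2-enal | O=C/C=C/[C@H](Br)[C@](C)(C=C)CC(OC)OC
F9 | step 17 | trimethylsilyl enol ether of 24 (silyl on the C15 oxygen) | O=C1CC[C@@H](O[Si](C)(C)C(C)(C)C)C(C)(C)/C1=C(/O[Si](C)(C)C)CC[C@H](Br)[C@](C)(C=C)CC(OC)OC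
F10 | step 17 | O-trimethylsilyl cyclobutanol photoadduct | O=C1CC[C@@H](O[Si](C)(C)C(C)(C)C)C(C)(C)C12CC3C2(O[Si](C)(C)C)CC[C@H](Br)[C@@]3(C)CC(OC)OC
F11 | step 23 | bis(trimethylsilyl enol ether) of 28 (C2=C20 and C15=C18) | C[Si](C)(C)OC1=C(CC2=C(O[Si](C)(C)C)CC[C@H](Br)[C@@]2(C)CC(OC)OC)C(C)(C)[C@H](OS(C)(=O)=O)CC1
F12 | step 23 | C7 methyl ether of spiro ketol 30 | O=C1CC[C@@H](OS(C)(=O)=O)C(C)(C)[C@@]12C[C@@H]3C(=O)CC[C@H](Br)[C@@]3(C)C[C@H]2OC
F13 | step 23 | tetracyclic C2,C15-diketone | O=C1CC[C@@H]2O[C@@H]3C[C@]4(C)[C@@H](Br)CCC(=O)[C@H]4C[C@]13C2(C)C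
F14 | step 23 | tetracyclic C2 ketone with C15 methyl carbinol | O=C1CC[C@@H]2O[C@@H]3C[C@]4(C)[C@@H](Br)CC[C@@](C)(O)[C@H]4C[C@]13C2(C)C
A1 | alternative 1 | nine-membered α-acetoxy ether with ring C allylsilane (C7 epimers) | C[Si](C)(C)CC1=C2C[C@@H]3[C@](C)(O[Si](CC)(CC)CC)CC[C@H](Br)[C@@]3(C)CC(OC(C)=O)O[C@@H](CC1)C2(C)C
A2 | alternative 1 | C15 triethylsilyl ether of 33 | C=C1CC[C@@H]2O[C@@H]3C[C@]4(C)[C@@H](Br)CC[C@@](C)(O[Si](CC)(CC)CC)[C@H]4C[C@]13C2(C)C
A3 | alternative 2 | 2-vinylidene decalone (allenyl ketone, C7 ketone) | C=C=C1C[C@@H]2[C@](C)(O[Si](CC)(CC)CC)CC[C@H](Br)[C@@]2(C)CC1=O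
A4 | alternative 2 | 4-methylpenta-1,3-diene | CC(C)=CC=C
A5 | alternative 2 | spiro methylenecyclohexene ketone | C=C1CC=CC(C)(C)[C@@]12C[C@@H]3[C@](C)(O[Si](CC)(CC)CC)CC[C@H](Br)[C@@]3(C)CC2=O
A6 | alternative 3 | tricyclic C7 alcohol with C2 ketone and C5 methylene | O=C1CCCC(C)(C)[C@@]12C[C@@H]3[C@](C)(O[Si](CC)(CC)CC)CC[C@H](Br)[C@@]3(C)C[C@H]2O
A7 | alternative 3 | tetracyclic C2 ketone, C15 O-triethylsilyl | O=C1CC[C@@H]2O[C@@H]3C[C@]4(C)[C@@H](Br)CC[C@@](C)(O[Si](CC)(CC)CC)[C@H]4C[C@]13C2(C)C
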